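**Strategy**

Everything rests on cutting the bond between C2 of the dihydropyranone ring (ring C) and C1' of the diprenylated anisole ring (ring B). C2 is the only stereocentre and at the same time the β-carbon of the C4 ketone, so the bond is made by a rhodium/chiral diene-catalysed asymmetric 1,4-addition of an arylboronic acid to the C2=C3 bond of a flat chromone. One operation joins both halves and sets the (2S) configuration. The precursors are 5,7-bis(methoxymethoxy)chromone and 4-methoxy-3,5-diprenylphenylboronic acid; the latter comes from 2,6-dibromoanisole by a double linear-selective prenyl Suzuki coupling and a sterically governed C–H borylation.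

Key step: step 4

Assumption: the sense of induction of the Ph-bod* diene with chromone 7 is taken by analogy with simple cyclic enones; it is to be checked by CD and chiral HPLC on the first run, and the antipodal ligand is used if the sense proves opposite. (Prenyl = 3-methylbut-2-enyl; MOM = methoxymethyl.)

**Route**

Step 1
Reactants: 1 2,6-dibromoanisole; 2 3-methylbut-2-enylboronic acid pinacol ester (prenyl-Bpin, 2.6 equiv)
Product: 3 2-methoxy-1,3-bis(3-methylbut-2-enyl)benzene
Conditions: Pd-PEPPSI-IPent (4 mol%), 5 M aq KOH, THF, 70 °C
Reagents that add atoms: none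
Why: Suzuki–Miyaura cross-coupling of an allylboronate, in which the bulky NHC ligand steers reductive elimination to the unsubstituted terminus of the allyl–palladium intermediate, so both C–Br bonds (each flanked only by the methoxy group) should be converted into linear prenyl groups.

Step 2
Reactants: 3 2-methoxy-1,3-bis(3-methylbut-2-enyl)benzene
Product: 5 [4-methoxy-3,5-bis(3-methylbut-2-enyl)phenyl]boronic acid, via aryl pinacol boronate 4 (not isolated)
Conditions: [Ir(OMe)(cod)]2 (1.5 mol%), dtbpy (3 mol%), B2pin2 (1.0 equiv), THF, 50 °C; then NaIO4 (3 equiv), NH4OAc, acetone/H2O, rt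
Reagents that add atoms: bis(pinacolato)diboron CC1(C)OB(OC1(C)C)B1OC(C)(C)C(C)(C)O1; water O
Why: Iridium-catalysed aromatic C–H borylation is sterically controlled, so only C4–H (the one ring C–H without an ortho substituent) should react while the hindered trisubstituted prenyl olefins are poor substrates for the iridium boryl species, and periodate cleavage of the pinacol ester in the same flask then frees the boronic acid.

Step 3
Reactants: 6 5,7-dihydroxychromone
Product: 7 5,7-bis(methoxymethoxy)-4H-chromen-4-one
Conditions: NaH (2.5 equiv), DMF, 0 °C; MOMCl (2.5 equiv), 0 °C to rt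
Reagents that add atoms: chloromethyl methyl ether COCCl
Why: Williamson-type O-alkylation (MOM acetal formation) of the bis-phenoxide, with sodium hydride chosen because the 5-OH is hydrogen-bonded to the C4 carbonyl and reacts sluggishly with amine bases.

Step 4
Reactants: 5 [4-methoxy-3,5-bis(3-methylbut-2-enyl)phenyl]boronic acid (1.5 equiv); 7 5,7-bis(methoxymethoxy)-4H-chromen-4-one
Product: 8 (2S)-5,7-bis(methoxymethoxy)-2-[4-methoxy-3,5-bis(3-methylbut-2-enyl)phenyl]chroman-4-one
Conditions: [RhCl(C2H4)2]2 (2.5 mol%), (S,S)-Ph-bod* (5.5 mol%), aq KOH (20 mol%), toluene/H2O (10:1), 40 °C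
Reagents that add atoms: none
Why: Hayashi–Miyaura mechanism: the aryl group of 5 is transmetalated to a hydroxorhodium(I)–diene complex, the aryl–rhodium species adds across the coordinated C2=C3 bond of 7 with the aryl going to C2 (the β-carbon of the C4 ketone), and the oxa-π-allyl rhodium enolate is protonated by water to release 8 and regenerate Rh–OH. The closest known reaction type is the rhodium/chiral diene-catalysed asymmetric 1,4-addition of arylboronic acids to chromones, 5,7-dioxygenated chromones included. No ring is closed; the step only joins ring B to C2 of the existing pyranone ring. The new C2 stereocentre is controlled by the catalyst alone: the C2-symmetric diene shields one enone face so that the aryl group is delivered to the Re face of C2, which corresponds to (2S). The step needs 1,4- over 1,2-addition, no reaction at the prenyl groups and no base-induced ring opening of the product (retro-oxa-Michael, which would racemise C2); the aryl–rhodium species inserts into the activated enone but not into unactivated trisubstituted olefins, and the low base loading, the mild temperature and the protection of both phenols (no chelating 5-OH, no deactivating phenoxide) should secure the rest.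

Step 5
Reactants: 8 (2S)-5,7-bis(methoxymethoxy)-2-[4-methoxy-3,5-bis(3-methylbut-2-enyl)phenyl]chroman-4-one
Product: 9 4-Methylabyssinone V, (2S)-5,7-dihydroxy-2-[4-methoxy-3,5-bis(3-methylbut-2-enyl)phenyl]chroman-4-one
Conditions: 3 M HCl in MeOH, 40 °C
Reagents that add atoms: none
Why: Acid-catalysed acetal exchange (MOM cleavage) with methanol; the prenyl groups flank a methyl ether and so cannot cyclise onto a free phenol, and C2 should keep its configuration because ring opening of the flavanone to the chalcone is slow under mild acid.

**Compound list**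

1 | 2,6-dibromoanisole (1,3-dibromo-2-methoxybenzene) | COc1c(Br)cccc1Br | starting material
2 | 3-methylbut-2-enylboronic acid pinacol ester (prenyl-Bpin) | CC(C)=CCB1OC(C)(C)C(C)(C)O1 | starting material
3 | 2-methoxy-1,3-bis(3-methylbut-2-enyl)benzene | COc1c(CC=C(C)C)cccc1CC=C(C)C | intermediate
4 | 2-[4-methoxy-3,5-bis(3-methylbut-2-enyl)phenyl]-4,4,5,5-tetramethyl-1,3,2-dioxaborolane | COc1c(CC=C(C)C)cc(B2OC(C)(C)C(C)(C)O2)cc1CC=C(C)C | intermediate (not isolated)
5 | [4-methoxy-3,5-bis(3-methylbut-2-enyl)phenyl]boronic acid | COc1c(CC=C(C)C)cc(B(O)O)cc1CC=C(C)C | intermediate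
6 | 5,7-dihydroxychromone (5,7-dihydroxy-4H-chromen-4-one) | O=C1C=COc2cc(O)cc(O)c12 | starting material
7 | 5,7-bis(methoxymethoxy)-4H-chromen-4-one | O=C1C=COc2cc(OCOC)cc(OCOC)c12 | intermediate
8 | (2S)-5,7-bis(methoxymethoxy)-2-[4-methoxy-3,5-bis(3-methylbut-2-enyl)phenyl]chroman-4-one | COc1c(CC=C(C)C)cc([C@@H]2CC(=O)c3c(OCOC)cc(OCOC)cc3O2)cc1CC=C(C)C | intermediate
9 | 4-Methylabyssinone V, (2S)-5,7-dihydroxy-2-[4-methoxy-3,5-bis(3-methylbut-2-enyl)phenyl]chroman-4-one | COc1c(CC=C(C)C)cc([C@@H]2CC(=O)c3c(O)cc(O)cc3O2)cc1CC=C(C)C | target

**Step count**

Total steps: 5. Longest linear sequence: 4 steps (steps 1, 2, 4, 5).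

**Steps most likely to fail**

Step 4. Carbometalation of the electron-rich 5,7-dialkoxychromone may be slow, so that protodeboronation of the boronic acid competes. Hydroxide may also open the product ring and erode the enantiomeric purity, or the facial selectivity may be poor. The fallback gives up catalyst control of the stereocentre. It sets out from 5 and 7: a palladium(II)-catalysed conjugate addition (Pd(TFA)2, 2,2'-bipyridine, NH4PF6, H2O, 1,2-dichloroethane, 60 °C; base-free, hence no ring opening) should give racemic 5,7-bis(methoxymethoxy)-2-[4-methoxy-3,5-bis(3-methylbut-2-enyl)phenyl]chroman-4-one F1. The enantiomers are then separated by preparative SFC on a chiral stationary phase; the (2R)-enantiomer F2 is set aside and the (2S)-enantiomer is compound 8, where the route is rejoined.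

Step 2. The iridium boryl and hydride species may hydroborate, isomerise or borylate the prenyl olefins instead of reacting only at the ring C–H. The fallback moves the borylation to an olefin-free substrate and the prenylation to the end. It sets out from 1: iridium-catalysed borylation ([Ir(OMe)(cod)]2, dtbpy, B2pin2, THF, 60 °C; C4–H is again the only unhindered ring C–H) should give 2-(3,5-dibromo-4-methoxyphenyl)-4,4,5,5-tetramethyl-1,3,2-dioxaborolane F3. Periodate cleavage (NaIO4, NH4OAc, acetone/H2O) then gives (3,5-dibromo-4-methoxyphenyl)boronic acid F4. The rhodium-catalysed 1,4-addition of F4 to 7 under the conditions of step 4 should give (2S)-2-(3,5-dibromo-4-methoxyphenyl)-5,7-bis(methoxymethoxy)chroman-4-one F5, since aryl bromides are inert to rhodium(I) under these conditions. A double Stille coupling of F5 with tributyl(3-methylbut-2-enyl)stannane (Pd(PPh3)4, DMF, 90 °C, neutral medium that leaves C2 untouched) comes back to the route at 8.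

Step 1. Reductive elimination may occur in part at the substituted allyl terminus and give branched (reverse-prenyl) isomers, or the sequence may stall after the first coupling while the allylboronate is protodeboronated by the strong base. The fallback replaces cross-coupling by stepwise halogen–metal exchange and copper-mediated SN2 allylation. It sets out from 1: n-BuLi (1.05 equiv), THF, −78 °C, then CuBr·SMe2 and prenyl bromide should give 1-bromo-2-methoxy-3-(3-methylbut-2-enyl)benzene F6. Repeating the same sequence on F6 comes back to the route at 3.

**Further compounds**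

F1 | step 4 | racemic 5,7-bis(methoxymethoxy)-2-[4-methoxy-3,5-bis(3-methylbut-2-enyl)phenyl]chroman-4-one | COc1c(CC=C(C)C)cc(C2CC(=O)c3c(OCOC)cc(OCOC)cc3O2)cc1CC=C(C)C
F2 | step 4 | (2R)-5,7-bis(methoxymethoxy)-2-[4-methoxy-3,5-bis(3-methylbut-2-enyl)phenyl]chroman-4-one | COc1c(CC=C(C)C)cc([C@H]2CC(=O)c3c(OCOC)cc(OCOC)cc3O2)cc1CC=C(C)C
F3 | step 2 | 2-(3,5-dibromo-4-methoxyphenyl)-4,4,5,5-tetramethyl-1,3,2-dioxaborolane | COc1c(Br)cc(B2OC(C)(C)C(C)(C)O2)cc1Br
F4 | step 2 | (3,5-dibromo-4-methoxyphenyl)boronic acid | COc1c(Br)cc(B(O)O)cc1Br
F5 | step 2 | (2S)-2-(3,5-dibromo-4-methoxyphenyl)-5,7-bis(methoxymethoxy)chroman-4-one | COc1c(Br)cc([C@@H]2CC(=O)c3c(OCOC)cc(OCOC)cc3O2)cc1Br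
F6 | step 1 | 1-bromo-2-methoxy-3-(3-methylbut-2-enyl)benzene | COc1c(Br)cccc1CC=C(C)C
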